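**Plan** (target numbering: quinone ring C1(=O), C2 bearing the side chain, C3–H, C4(=O); benzenoid ring C4a, C5–OH to C8–OH, C8a)
1. Retrosynthesis: remove the two phenol acetals and the C1 oxygen (quinone from a 1-naphthol), then cut C2–C3 and C4–C4a of the quinone ring in one operation, then the acetyl C–C bond at C2, the ester C–O bond and the alkyne–carbonyl bond.
2. Enabling feature: C3(H)–C4(=O) is a latent ketene CH=C=O lying between an alkenyl carbon (C2) and the free ortho CH (C4a) of a 2,5-dioxygenated benzene ring. A (Z)-β-aryl enone diazo ketone therefore gives the second ring by Wolff shift of C2 onto C3 and 6π closure of C4 onto C4a.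
3. Forward: aryl alkyne + Weinreb amide → ynone → (S)-propargylic alcohol → trans-hydrostannation (aryl cis to the future acyl group) → senecioate, acetyl, diazo → Wolff/6π benzannulation → oxidation to the quinone → acetal removal.
4. Stereochemistry: the single (S) center is set by catalyst-controlled asymmetric transfer hydrogenation of the ynone and is never part of a reacting center afterwards. The alkene geometry needed for ring closure comes from anti hydrostannation and a retentive Stille coupling.

Key step: step 10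

Remark: compounds 1, 4 and 12 and the reagents named in the steps are taken as purchased.

**Step 1**
Reactants: 1 2,5-dihydroxybenzaldehyde
Product: 2 2,5-bis(methoxymethoxy)benzaldehyde
Conditions: MOMCl, i-Pr2NEt, CH2Cl2, 0 → 40 °C
Reagents that add atoms: chloromethyl methyl ether, COCCl
Why: O-alkylation of both phenols with the α-chloro ether under amine base leaves the aldehyde untouched and gives aryl acetals that tolerate the later organometallic, basic, photochemical and oxidative steps.

**Step 2**
Reactants: 2 2,5-bis(methoxymethoxy)benzaldehyde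
Product: 3 2-ethynyl-1,4-bis(methoxymethoxy)benzene
Conditions: dimethyl (1-diazo-2-oxopropyl)phosphonate, K2CO3, MeOH, 25 °C
Reagents that add atoms: dimethyl (1-diazo-2-oxopropyl)phosphonate, CC(=O)C(=[N+]=[N-])P(=O)(OC)OC
Why: Seyferth–Gilbert homologation in the Ohira–Bestmann variant converts the aryl aldehyde to the terminal alkyne under carbonate/methanol conditions that do not affect the acetals.

**Step 3**
Reactants: 4 4-methylpent-3-enoic acid
Product: 6 N-methoxy-N,4-dimethylpent-3-enamide, via acyl imidazolide 5 (not isolated)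
Conditions: CDI, CH2Cl2, 25 °C; then MeNH(OMe)·HCl, 25 °C
Reagents that add atoms: 1,1'-carbonyldiimidazole, O=C(n1ccnc1)n1ccnc1 (imidazolyl group of 5); N,O-dimethylhydroxylamine hydrochloride, Cl.CNOC
Why: Acyl imidazolide activation followed by aminolysis (Weinreb amide synthesis) is mild enough to keep the β,γ-alkene out of conjugation.

**Step 4**
Reactants: 3 2-ethynyl-1,4-bis(methoxymethoxy)benzene, 6 N-methoxy-N,4-dimethylpent-3-enamide
Product: 9 1-[2,5-bis(methoxymethoxy)phenyl]-6-methylhept-5-en-1-yn-3-one, via lithium acetylide 7 (not isolated), via chelated tetrahedral adduct 8 (not isolated)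
Conditions: n-BuLi, THF, −78 °C; then 6, −78 → −20 °C; AcOH quench at −78 °C
Reagents that add atoms: n-butyllithium, [Li]CCCC (lithium of 7 and 8)
Why: Acetylide addition to a Weinreb amide stops at the chelated adduct, which gives the ynone only on the cold acidic quench, so over-addition and conjugate addition of the released amine should be avoided.

**Step 5**
Reactants: 9 1-[2,5-bis(methoxymethoxy)phenyl]-6-methylhept-5-en-1-yn-3-one
Product: 10 (3S)-1-[2,5-bis(methoxymethoxy)phenyl]-6-methylhept-5-en-1-yn-3-ol
Conditions: Ru[(S,S)-TsNCH(Ph)CH(Ph)NH](p-cymene) (1 mol %), i-PrOH, 25 °C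
Reagents that add atoms: none
Why: Noyori asymmetric transfer hydrogenation of an alkynyl ketone, in which the (S,S)-catalyst places the alkynyl group where an aryl group sits in aryl ketone reductions and should deliver hydride to the face that gives the (S)-carbinol, without alkoxide base that could move the skipped alkene.

**Step 6**
Reactants: 10 (3S)-1-[2,5-bis(methoxymethoxy)phenyl]-6-methylhept-5-en-1-yn-3-ol
Product: 11 (1Z,3S)-1-[2,5-bis(methoxymethoxy)phenyl]-6-methyl-2-(tributylstannyl)hepta-1,5-dien-3-ol
Conditions: Bu3SnH, [Cp*RuCl]4 (1.5 mol %), CH2Cl2, 25 °C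
Reagents that add atoms: tributyltin hydride, CCCC[SnH](CCCC)CCCC
Why: Ruthenium-catalyzed trans-hydrostannation of a propargylic alcohol, in which hydrogen bonding of the free OH to the Ru–Cl unit steers tin to the proximal alkyne carbon and H and Sn add anti, so the aryl ring ends cis to tin.

**Step 7**
Reactants: 11 (1Z,3S)-1-[2,5-bis(methoxymethoxy)phenyl]-6-methyl-2-(tributylstannyl)hepta-1,5-dien-3-ol, 12 3-methylbut-2-enoic acid
Product: 13 (1Z,3S)-1-[2,5-bis(methoxymethoxy)phenyl]-6-methyl-2-(tributylstannyl)hepta-1,5-dien-3-yl 3-methylbut-2-enoate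
Conditions: DCC, DMAP (cat.), CH2Cl2, 0 → 25 °C
Reagents that add atoms: none
Why: Steglich esterification installs the target's ester early, where it also protects the carbinol through the ketene step; the neutral conditions should leave the C–Sn bond and the conjugated acid unchanged, and the C–O bond of the stereocenter is not broken.

**Step 8**
Reactants: 13 (1Z,3S)-1-[2,5-bis(methoxymethoxy)phenyl]-6-methyl-2-(tributylstannyl)hepta-1,5-dien-3-yl 3-methylbut-2-enoate
Product: 14 (3Z,4S)-3-[2,5-bis(methoxymethoxy)benzylidene]-7-methyl-2-oxooct-6-en-4-yl 3-methylbut-2-enoate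
Conditions: AcCl (3 equiv), Pd2(dba)3 (2.5 mol %), AsPh3 (10 mol %), CuI (10 mol %), THF, 50 °C
Reagents that add atoms: acetyl chloride, CC(Cl)=O
Why: Stille acylation of an alkenylstannane with an acid chloride proceeds with retention of alkene geometry, so the acetyl group ends cis to the aryl ring, and the excess of AcCl keeps zerovalent palladium trapped as the acylpalladium chloride and away from the allylic ester.

**Step 9**
Reactants: 14 (3Z,4S)-3-[2,5-bis(methoxymethoxy)benzylidene]-7-methyl-2-oxooct-6-en-4-yl 3-methylbut-2-enoate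
Product: 16 (3Z,4S)-3-[2,5-bis(methoxymethoxy)benzylidene]-1-diazo-7-methyl-2-oxooct-6-en-4-yl 3-methylbut-2-enoate, via trifluoroacetyl diketone 15 (not isolated)
Conditions: LiN(SiMe3)2, THF, −78 °C; CF3CO2CH2CF3, −78 °C; cold aq. HCl work-up; then MsN3, Et3N, H2O, MeCN, 25 °C
Reagents that add atoms: 2,2,2-trifluoroethyl trifluoroacetate, O=C(OCC(F)(F)F)C(F)(F)F (trifluoroacetyl group of 15); methanesulfonyl azide, CS(=O)(=O)N=[N+]=[N-]
Why: Danheiser detrifluoroacetylative diazo transfer, in which the kinetic methyl enolate is trifluoroacetylated at −78 °C and the activated methylene then takes the diazo group from MsN3 with loss of the trifluoroacetyl group, a sequence designed for base-sensitive enones and expected to be faster at −78 °C than attack of the enolate on the hindered conjugated ester.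

**Step 10**
Reactants: 16 (3Z,4S)-3-[2,5-bis(methoxymethoxy)benzylidene]-1-diazo-7-methyl-2-oxooct-6-en-4-yl 3-methylbut-2-enoate
Product: 19 (1S)-1-[4-hydroxy-5,8-bis(methoxymethoxy)naphthalen-2-yl]-4-methylpent-3-en-1-yl 3-methylbut-2-enoate, via vinylketene 17 (not isolated), via cyclohexadienone 18 (not isolated)
Conditions: hν (blue LED, 450 nm), toluene (0.01 M, degassed), 25 °C; then 60 °C
Reagents that add atoms: none
Why: Excitation of the diazo ketone expels N2 with a concerted 1,2-shift of the alkenyl carbon from the carbonyl carbon to the diazo carbon (Wolff rearrangement), which makes the first new C–C bond and gives vinylketene 17 with the aryl ring cis to the ketenyl group. Thermal 6π electrocyclization across the ketene C=C, the alkene and the adjacent arene C=C then joins the ketene carbon to the free ortho CH (second new bond) to give dienone 18, which enolizes to naphthol 19. The closest known reaction types are the photochemical Wolff generation of vinylketenes from α,β-unsaturated diazomethyl ketones and the aryl-vinylketene electrocyclization that ends cyclobutenone- and carbene-based benzannulations. The new six-membered ring closes in a disrotatory 6π mode and ends aromatic, so no stereocenter is created and the (S) carbinol, which is not involved, is kept. The step needs the Z geometry, secured by steps 6 and 8 and protected by irradiating beyond the styrenyl enone absorption, and closure at the unsubstituted ortho carbon, the only one that can rearomatize. It also needs the electrocyclization to outrun [2+2] addition of the ketene to the prenyl alkene, which the electron-rich arene, high dilution and a temperature well below that of ketene–alkene cycloadditions should secure.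

**Step 11**
Reactants: 19 (1S)-1-[4-hydroxy-5,8-bis(methoxymethoxy)naphthalen-2-yl]-4-methylpent-3-en-1-yl 3-methylbut-2-enoate
Product: 20 (1S)-1-[5,8-bis(methoxymethoxy)-1,4-dioxo-1,4-dihydronaphthalen-2-yl]-4-methylpent-3-en-1-yl 3-methylbut-2-enoate
Conditions: (KO3S)2NO, KH2PO4, acetone/H2O, 0 → 25 °C
Reagents that add atoms: potassium nitrosodisulfonate, [K+].[K+].[O-]S(=O)(=O)N([O])S(=O)(=O)[O-]
Why: Teuber oxidation of a para-unsubstituted 1-naphthol with Fremy's radical should give the 1,4-quinone, and the buffered aqueous medium does not touch the ester, the acetals or the alkenes.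

**Step 12**
Reactants: 20 (1S)-1-[5,8-bis(methoxymethoxy)-1,4-dioxo-1,4-dihydronaphthalen-2-yl]-4-methylpent-3-en-1-yl 3-methylbut-2-enoate
Product: 21 alkannin β,β-dimethylacrylate, (1S)-1-(5,8-dihydroxy-1,4-dioxo-1,4-dihydronaphthalen-2-yl)-4-methylpent-3-en-1-yl 3-methylbut-2-enoate
Conditions: 3 M aq. HCl, THF, 40 °C
Reagents that add atoms: none
Why: Acid hydrolysis of the two aryl methoxymethyl acetals is eased by hydrogen bonding of each freed phenol to the peri quinone carbonyl, while the secondary senecioate and the trisubstituted alkene should tolerate dilute aqueous acid and the stereocenter is not involved.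

**Compound list**
1 | 2,5-dihydroxybenzaldehyde | O=Cc1cc(O)ccc1O | starting material
2 | 2,5-bis(methoxymethoxy)benzaldehyde | O=Cc1cc(OCOC)ccc1OCOC | intermediate
3 | 2-ethynyl-1,4-bis(methoxymethoxy)benzene | C#Cc1cc(OCOC)ccc1OCOC | intermediate
4 | 4-methylpent-3-enoic acid | CC(C)=CCC(=O)O | starting material
5 | 1-(4-methylpent-3-enoyl)imidazole (acyl imidazolide) | CC(C)=CCC(=O)n1ccnc1 | intermediate
6 | N-methoxy-N,4-dimethylpent-3-enamide | CC(C)=CCC(=O)N(C)OC | intermediate
7 | {[2,5-bis(methoxymethoxy)phenyl]ethynyl}lithium | [Li]C#Cc1cc(OCOC)ccc1OCOC | intermediate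
8 | lithium 1-[2,5-bis(methoxymethoxy)phenyl]-3-[methoxy(methyl)amino]-6-methylhept-5-en-1-yn-3-olate (chelated tetrahedral adduct) | CC(C)=CCC(O[Li])(C#Cc1cc(OCOC)ccc1OCOC)N(C)OC | intermediate
9 | 1-[2,5-bis(methoxymethoxy)phenyl]-6-methylhept-5-en-1-yn-3-one | CC(C)=CCC(=O)C#Cc1cc(OCOC)ccc1OCOC | intermediate
10 | (3S)-1-[2,5-bis(methoxymethoxy)phenyl]-6-methylhept-5-en-1-yn-3-ol | CC(C)=CC[C@H](O)C#Cc1cc(OCOC)ccc1OCOC | intermediate
11 | (1Z,3S)-1-[2,5-bis(methoxymethoxy)phenyl]-6-methyl-2-(tributylstannyl)hepta-1,5-dien-3-ol (aryl cis to tin) | CC(C)=CC[C@H](O)/C(=C/c1cc(OCOC)ccc1OCOC)[Sn](CCCC)(CCCC)CCCC | intermediate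
12 | 3-methylbut-2-enoic acid | CC(C)=CC(=O)O | starting material
13 | (1Z,3S)-1-[2,5-bis(methoxymethoxy)phenyl]-6-methyl-2-(tributylstannyl)hepta-1,5-dien-3-yl 3-methylbut-2-enoate | CC(C)=CC[C@H](OC(=O)C=C(C)C)/C(=C/c1cc(OCOC)ccc1OCOC)[Sn](CCCC)(CCCC)CCCC | intermediate
14 | (3Z,4S)-3-[2,5-bis(methoxymethoxy)benzylidene]-7-methyl-2-oxooct-6-en-4-yl 3-methylbut-2-enoate (aryl cis to acetyl) | CC(C)=CC[C@H](OC(=O)C=C(C)C)/C(=C/c1cc(OCOC)ccc1OCOC)C(C)=O | intermediate
15 | (5Z,6S)-5-[2,5-bis(methoxymethoxy)benzylidene]-1,1,1-trifluoro-9-methyl-2,4-dioxodec-8-en-6-yl 3-methylbut-2-enoate | CC(C)=CC[C@H](OC(=O)C=C(C)C)/C(=C/c1cc(OCOC)ccc1OCOC)C(=O)CC(=O)C(F)(F)F | intermediate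
16 | (3Z,4S)-3-[2,5-bis(methoxymethoxy)benzylidene]-1-diazo-7-methyl-2-oxooct-6-en-4-yl 3-methylbut-2-enoate | CC(C)=CC[C@H](OC(=O)C=C(C)C)/C(=C/c1cc(OCOC)ccc1OCOC)C(=O)C=[N+]=[N-] | intermediate
17 | (3E,4S)-3-[2,5-bis(methoxymethoxy)benzylidene]-7-methyl-1-oxoocta-1,6-dien-4-yl 3-methylbut-2-enoate (vinylketene, aryl cis to the ketenyl group) | CC(C)=CC[C@H](OC(=O)C=C(C)C)/C(C=C=O)=C/c1cc(OCOC)ccc1OCOC | intermediate
18 | (1S)-1-[5,8-bis(methoxymethoxy)-4-oxo-4,4a-dihydronaphthalen-2-yl]-4-methylpent-3-en-1-yl 3-methylbut-2-enoate (C4a configuration not defined, lost on enolization) | CC(C)=CC[C@H](OC(=O)C=C(C)C)C1=CC(=O)C2C(OCOC)=CC=C(OCOC)C2=C1 | intermediate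
19 | (1S)-1-[4-hydroxy-5,8-bis(methoxymethoxy)naphthalen-2-yl]-4-methylpent-3-en-1-yl 3-methylbut-2-enoate | CC(C)=CC[C@H](OC(=O)C=C(C)C)c1cc(O)c2c(OCOC)ccc(OCOC)c2c1 | intermediate
20 | (1S)-1-[5,8-bis(methoxymethoxy)-1,4-dioxo-1,4-dihydronaphthalen-2-yl]-4-methylpent-3-en-1-yl 3-methylbut-2-enoate | CC(C)=CC[C@H](OC(=O)C=C(C)C)C1=CC(=O)c2c(OCOC)ccc(OCOC)c2C1=O | intermediate
21 | alkannin β,β-dimethylacrylate, (1S)-1-(5,8-dihydroxy-1,4-dioxo-1,4-dihydronaphthalen-2-yl)-4-methylpent-3-en-1-yl 3-methylbut-2-enoate | CC(C)=CC[C@H](OC(=O)C=C(C)C)C1=CC(=O)c2c(O)ccc(O)c2C1=O | target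

**Totals**
Total step count: 12. Longest linear sequence: 11 steps (steps 1, 2, 4 to 12, from 1).

**Steps most likely to fail**

Step 10. The vinylketene may be consumed before it closes onto the arene, by light-induced E/Z scrambling of the styrenyl alkene or by intramolecular [2+2] addition to the prenyl alkene. The fallback sets out from 16. The Wolff rearrangement would be run in the dark in the presence of water (AgO2CPh, Et3N, THF/H2O, 25 °C), so that the ketene is trapped at once as the homologated acid F1, in which the aryl ring stays cis to the CH2CO2H arm. Activation with (CF3CO)2O and 2,6-lutidine in CH2Cl2 at −20 °C would give the mixed anhydride F2, which should close by intramolecular Friedel–Crafts acylation at the ortho CH next to the acetal oxygen. Enolization of the resulting ketone gives 19, where the route is rejoined.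

Step 8. Transmetalation at the α-branched, trisubstituted stannane may be slow, so that protodestannylation or ionization of the allylic ester by zerovalent palladium takes over. The fallback sets out from 11 and avoids palladium. Tin–lithium exchange on the free alcohol (MeLi, 2.2 equiv, THF, −78 °C) would give, with retention of geometry, the alkoxide/alkenyllithium dianion F3. Acylation with N-methoxy-N-methylacetamide and a cold AcOH quench would give the hydroxy enone F4. Steglich esterification of F4 with 12 (DCC, DMAP, CH2Cl2) comes back to 14.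

Step 9. The lithium enolate may attack the neighboring ester (O-to-C acyl transfer), or the allylic ester may be displaced under the amine conditions. The fallback sets out from 13 and uses no enolate. Iododestannylation (I2, CH2Cl2, 0 °C) would give, with retention, the alkenyl iodide F5. Hydroxycarbonylation (Pd(OAc)2, PPh3, CO 1 atm, K2CO3, DMF/H2O, 50 °C) would give the acrylic acid F6. 1-Chloro-N,N,2-trimethylprop-1-en-1-amine (CH2Cl2, 0 °C) would give the acid chloride F7, which is acylated onto Me3SiCHN2 (MeCN/THF, 0 °C) to give 16, where the route is rejoined.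

**Further compounds**
F1 | step 10 | (3E,4S)-3-[2,5-bis(methoxymethoxy)benzylidene]-7-methyl-4-[(3-methylbut-2-enoyl)oxy]oct-6-enoic acid | CC(C)=CC[C@H](OC(=O)C=C(C)C)/C(CC(=O)O)=C/c1cc(OCOC)ccc1OCOC
F2 | step 10 | mixed anhydride of F1 with trifluoroacetic acid | CC(C)=CC[C@H](OC(=O)C=C(C)C)/C(CC(=O)OC(=O)C(F)(F)F)=C/c1cc(OCOC)ccc1OCOC
F3 | step 8 | dilithium alkoxide/alkenyllithium derived from 11 (lithium in place of tin, aryl cis to lithium) | CC(C)=CC[C@H](O[Li])/C([Li])=C/c1cc(OCOC)ccc1OCOC
F4 | step 8 | (3Z,4S)-3-[2,5-bis(methoxymethoxy)benzylidene]-4-hydroxy-7-methyloct-6-en-2-one | CC(C)=CC[C@H](O)/C(=C/c1cc(OCOC)ccc1OCOC)C(C)=O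
F5 | step 9 | (1Z,3S)-1-[2,5-bis(methoxymethoxy)phenyl]-2-iodo-6-methylhepta-1,5-dien-3-yl 3-methylbut-2-enoate | CC(C)=CC[C@H](OC(=O)C=C(C)C)/C(I)=C/c1cc(OCOC)ccc1OCOC
F6 | step 9 | (2Z)-3-[2,5-bis(methoxymethoxy)phenyl]-2-{(1S)-4-methyl-1-[(3-methylbut-2-enoyl)oxy]pent-3-en-1-yl}prop-2-enoic acid | CC(C)=CC[C@H](OC(=O)C=C(C)C)/C(=C/c1cc(OCOC)ccc1OCOC)C(=O)O
F7 | step 9 | (2Z)-3-[2,5-bis(methoxymethoxy)phenyl]-2-{(1S)-4-methyl-1-[(3-methylbut-2-enoyl)oxy]pent-3-en-1-yl}prop-2-enoyl chloride | CC(C)=CC[C@H](OC(=O)C=C(C)C)/C(=C/c1cc(OCOC)ccc1OCOC)C(Cl)=O
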